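**Retrosynthetic overview**

1. The ten-membered carbocycle is closed last, at C9–C10, by an intramolecular Nozaki–Hiyama–Kishi addition of a (Z)-α-iodo-enal to an α-acyloxy aldehyde (sets C9).
2. C7–C8 comes from a Barbier union of a 3-(bromomethyl)butenolide with 2,2-dimethoxyacetaldehyde, followed by O8 acylation; C7 and C8 are relayed from C6, and the α-methylene lactone appears by allylic transposition.
3. Key step, the C6–O bond: iridium-catalysed enantioconvergent allylic esterification of a racemic alkenyl vinyl carbinol with 2-(bromomethyl)acrylic acid (the only absolute stereocontrol event), then ring-closing metathesis to the butenolide (first ring).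
4. The carbinol comes from vinyl addition to a trisubstituted enal built by hydroxyl-directed anti-carbomagnesiation of a butynediol monoether (C4=C5 geometry) and a Z-selective iodo-Wittig reaction (C1=C10 geometry).
5. Ring order: butenolide → α-methylene-γ-lactone → cyclodecadiene.

Assumptions: labels C1–C15 follow germacranolide numbering (lactone O on C6, ester O on C8, OH on C9, CHO = C14, CH2OH = C15); every compound entered as a reactant other than the diol of step 1 is bought, including (2R)-2-methylbutanoic acid; the ligand enantiomer quoted in step 8 is taken to give the (3S)-ester, and its antipode is used if the sense of induction proves opposite. TES = triethylsilyl, TBSO = tert-butyldimethylsilyloxy, DIC = N,N'-diisopropylcarbodiimide, PPTS = pyridinium p-toluenesulfonate, L* = (S)-BINOL N-(5H-dibenzo[b,f]azepin-5-yl) phosphoramidite.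

**Route**

Step 1
Reactants: 1 but-2-yne-1,4-diol
Product: 2 4-(triethylsilyloxy)but-2-yn-1-ol
Conditions: TESCl (1.0 equiv), imidazole (1.2 equiv), 1 (3 equiv), DMF, 0 °C
Reagents that add atoms: chlorotriethylsilane CC[Si](CC)(CC)Cl
Why: statistical monosilylation with the cheap diol in excess (silyl ether formation) leaves one free hydroxyl to direct step 2.

Step 2
Reactants: 2 4-(triethylsilyloxy)but-2-yn-1-ol; 3 [2-(1,3-dioxolan-2-yl)ethyl]magnesium bromide
Product: 5 (2E)-2-[2-(1,3-dioxolan-2-yl)ethyl]-4-(triethylsilyloxy)but-2-en-1-ol, via alkenylmagnesium chelate 4 (not isolated)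
Conditions: 3 (3.0 equiv, 0.5 M in THF), CuI (10 mol %), THF, −20 → 25 °C; then sat. aq. NH4Cl
Reagents that add atoms: none
Why: hydroxyl-directed anti-carbomagnesiation (copper-catalysed Grignard addition to a propargylic alkoxide) puts the alkyl group on the alkyne carbon next to the alkoxide and magnesium on the far carbon in a five-membered chelate, so protonation gives only the alkene with C3 and C6 cis, which is the C4=C5 geometry of the target.

Step 3
Reactants: 5 (2E)-2-[2-(1,3-dioxolan-2-yl)ethyl]-4-(triethylsilyloxy)but-2-en-1-ol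
Product: 6 (2E)-1-(TBSO)-2-[2-(1,3-dioxolan-2-yl)ethyl]-4-(triethylsilyloxy)but-2-ene
Conditions: TBSCl (1.2 equiv), imidazole (2 equiv), DMF, 25 °C
Reagents that add atoms: tert-butyldimethylsilyl chloride CC(C)(C)[Si](C)(C)Cl
Why: routine silylation of the primary allylic alcohol (silyl ether formation) installs the O15 protecting group that is carried to step 12.

Step 4
Reactants: 6 (2E)-1-(TBSO)-2-[2-(1,3-dioxolan-2-yl)ethyl]-4-(triethylsilyloxy)but-2-ene
Product: 7 (4E)-4-(TBSO-methyl)-6-hydroxyhex-4-enal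
Conditions: PPTS (0.3 equiv), acetone/H2O (9:1), 55 °C
Reagents that add atoms: water O
Why: mild acid hydrolysis cleaves the labile triethylsilyl ether and the dioxolane (acetal hydrolysis) while the far more stable primary tert-butyldimethylsilyl ether survives.

Step 5
Reactants: 7 (4E)-4-(TBSO-methyl)-6-hydroxyhex-4-enal; 8 (1,3-dioxolan-2-ylmethyl)triphenylphosphonium bromide
Product: 12 (2E,6Z)-3-(TBSO-methyl)-7-(1,3-dioxolan-2-yl)-7-iodohepta-2,6-dien-1-ol, via phosphorus ylide 9 (not isolated), via iodophosphonium iodide 10 (not isolated), via iodo ylide 11 (not isolated)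
Conditions: 8 (2.6 equiv), NaN(SiMe3)2 (2.6 equiv), THF, 0 °C; I2 (2.5 equiv), −78 °C; NaN(SiMe3)2 (2.4 equiv), −78 → −20 °C; then 7, −78 → −20 °C (one equivalent of 11 is used up by the free hydroxyl)
Reagents that add atoms: iodine II
Why: Z-selective α-iodo Wittig olefination (Stork–Zhao type, here with an acetal-bearing ylide) goes through the kinetically formed cis-oxaphosphetane, so iodine ends up cis to the chain and the masked formyl group trans, which is the C1=C10 geometry of the target.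

Step 6
Reactants: 12 (2E,6Z)-3-(TBSO-methyl)-7-(1,3-dioxolan-2-yl)-7-iodohepta-2,6-dien-1-ol
Product: 13 (2E,6Z)-3-(TBSO-methyl)-7-(1,3-dioxolan-2-yl)-7-iodohepta-2,6-dienal
Conditions: activated MnO2 (15 equiv), CH2Cl2, 25 °C
Reagents that add atoms: none
Why: allylic oxidation on MnO2 gives the enal without touching the alkenyl iodide or the acetal and without isomerising the C4=C5 bond.

Step 7
Reactants: 13 (2E,6Z)-3-(TBSO-methyl)-7-(1,3-dioxolan-2-yl)-7-iodohepta-2,6-dienal; 14 vinylmagnesium bromide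
Product: 15 rac-(4E,8Z)-5-(TBSO-methyl)-9-(1,3-dioxolan-2-yl)-9-iodonona-1,4,8-trien-3-ol
Conditions: 14 (1.3 equiv), THF, −78 °C; then sat. aq. NH4Cl
Reagents that add atoms: none
Why: clean 1,2-Grignard addition to the β,β-disubstituted enal gives the bis-allylic alcohol as a racemate, whose C6 configuration is fixed in step 8.

Step 8
Reactants: 15 rac-(4E,8Z)-5-(TBSO-methyl)-9-(1,3-dioxolan-2-yl)-9-iodonona-1,4,8-trien-3-ol; 16 2-(bromomethyl)prop-2-enoic acid
Product: 17 (3S,4E,8Z)-5-(TBSO-methyl)-9-(1,3-dioxolan-2-yl)-9-iodonona-1,4,8-trien-3-yl 2-(bromomethyl)prop-2-enoate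
Conditions: [Ir(cod)Cl]2 (3 mol %), L* (12 mol %), 16 (1.5 equiv), Zn(OTf)2 (5 mol %), 1,2-dichloroethane, 25 °C
Reagents that add atoms: none
Why: Proposed new method: the phosphoramidite–olefin iridium catalyst binds the unsubstituted vinyl group of either enantiomer of 15, acid-assisted loss of water gives a trivalent η3-allyliridium whose diastereomers interconvert by η3–η1–η3 at the CH2 terminus, and the carboxylate of 16 attacks the substituted terminus anti to iridium, so both enantiomers converge on the (3S)-ester with the C6–O bond of the future lactone in place; the closest known reaction type is the iridium-catalysed enantioconvergent etherification and amination of racemic branched allylic alcohols, extended here to a carboxylic acid nucleophile and an alkenyl vinyl carbinol.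

Step 9
Reactants: 17 (3S,4E,8Z)-5-(TBSO-methyl)-9-(1,3-dioxolan-2-yl)-9-iodonona-1,4,8-trien-3-yl 2-(bromomethyl)prop-2-enoate
Product: 18 (5R)-3-(bromomethyl)-5-[(1E,5Z)-2-(TBSO-methyl)-6-(1,3-dioxolan-2-yl)-6-iodohexa-1,5-dien-1-yl]furan-2(5H)-one
Conditions: second-generation Hoveyda–Grubbs catalyst (5 mol %), toluene (0.01 M), 80 °C
Reagents that add atoms: none
Why: ring-closing metathesis between the two terminal alkenes (the trisubstituted alkenes are inert) closes the butenolide with loss of ethene and leaves the C6 stereocentre untouched.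

Step 10
Reactants: 18 (5R)-3-(bromomethyl)-5-[(1E,5Z)-2-(TBSO-methyl)-6-(1,3-dioxolan-2-yl)-6-iodohexa-1,5-dien-1-yl]furan-2(5H)-one; 19 2,2-dimethoxyacetaldehyde
Product: 20 (4R,5R)-4-[(1R)-1-hydroxy-2,2-dimethoxyethyl]-3-methylidene-5-[(1E,5Z)-2-(TBSO-methyl)-6-(1,3-dioxolan-2-yl)-6-iodohexa-1,5-dien-1-yl]oxolan-2-one
Conditions: Zn dust (3 equiv), 19 (60% in water, 3 equiv), THF/sat. aq. NH4Cl (2:1), 0 → 25 °C
Reagents that add atoms: none
Why: Barbier allylation with allylic transposition has the allylzinc attack the aldehyde through C7 on the face anti to the C6 side chain in a chair transition state with the aldehyde substituent equatorial, which sets C7 (trans-lactone) and C8 and unveils the α-methylene lactone.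

Step 11
Reactants: 20 (4R,5R)-4-[(1R)-1-hydroxy-2,2-dimethoxyethyl]-3-methylidene-5-[(1E,5Z)-2-(TBSO-methyl)-6-(1,3-dioxolan-2-yl)-6-iodohexa-1,5-dien-1-yl]oxolan-2-one; 21 (2R)-2-methylbutanoic acid
Product: 22 (1R)-2,2-dimethoxy-1-[(2R,3S)-4-methylidene-5-oxo-2-[(1E,5Z)-2-(TBSO-methyl)-6-(1,3-dioxolan-2-yl)-6-iodohexa-1,5-dien-1-yl]oxolan-3-yl]ethyl (2R)-2-methylbutanoate
Conditions: 21 (1.5 equiv), DIC (1.6 equiv), DMAP (0.1 equiv), CH2Cl2, 0 °C
Reagents that add atoms: none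
Why: Steglich esterification of the only free hydroxyl proceeds without epimerising the α-stereocentre of 21 under carbodiimide activation at 0 °C.

Step 12
Reactants: 22 (1R)-2,2-dimethoxy-1-[(2R,3S)-4-methylidene-5-oxo-2-[(1E,5Z)-2-(TBSO-methyl)-6-(1,3-dioxolan-2-yl)-6-iodohexa-1,5-dien-1-yl]oxolan-3-yl]ethyl (2R)-2-methylbutanoate
Product: 23 (1R)-1-[(2R,3S)-2-[(1E,5Z)-6-formyl-2-(hydroxymethyl)-6-iodohexa-1,5-dien-1-yl]-4-methylidene-5-oxooxolan-3-yl]-2-oxoethyl (2R)-2-methylbutanoate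
Conditions: TFA/H2O (9:1), CH2Cl2, 0 → 20 °C
Reagents that add atoms: water O
Why: one acid hydrolysis removes both acetals (C9 and C14 become aldehydes) and the silyl ether, and there is no adjacent free hydroxyl that could take up the C8 acyl group.

Step 13
Reactants: 23 (1R)-1-[(2R,3S)-2-[(1E,5Z)-6-formyl-2-(hydroxymethyl)-6-iodohexa-1,5-dien-1-yl]-4-methylidene-5-oxooxolan-3-yl]-2-oxoethyl (2R)-2-methylbutanoate
Product: 24 [(3aS,4R,5S,6E,10E,11aR)-6-formyl-5-hydroxy-10-(hydroxymethyl)-3-methylidene-2-oxo-3a,4,5,8,9,11a-hexahydrocyclodeca[b]furan-4-yl] (2R)-2-methylbutanoate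
Conditions: CrCl2 (10 equiv), NiCl2 (0.1 equiv), DMSO/THF (3:1), slow addition of 23 to 2 mM, 25 °C; then sat. aq. NH4Cl
Reagents that add atoms: none
Why: in this intramolecular Nozaki–Hiyama–Kishi reaction the alkenylchromium formed at C10 with retention adds to the C9 aldehyde, the ring can close only with C9 cis to C2, and polar Felkin–Anh attack anti to the C8 acyloxy group is expected to give the 9S alcohol cis to the ester.

**Compound list**

1 | but-2-yne-1,4-diol | OCC#CCO | starting material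
2 | 4-(triethylsilyloxy)but-2-yn-1-ol | CC[Si](CC)(CC)OCC#CCO | intermediate
3 | [2-(1,3-dioxolan-2-yl)ethyl]magnesium bromide | Br[Mg]CCC1OCCO1 | starting material
4 | bromomagnesium (2Z)-3-(bromomagnesio)-2-[2-(1,3-dioxolan-2-yl)ethyl]-4-(triethylsilyloxy)but-2-en-1-olate (alkenylmagnesium chelate) | Br[Mg]/C(CO[Si](CC)(CC)CC)=C(/CCC1OCCO1)CO[Mg]Br | intermediate
5 | (2E)-2-[2-(1,3-dioxolan-2-yl)ethyl]-4-(triethylsilyloxy)but-2-en-1-ol | CC[Si](CC)(CC)OC/C=C(/CO)CCC1OCCO1 | intermediate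
6 | (2E)-1-(TBSO)-2-[2-(1,3-dioxolan-2-yl)ethyl]-4-(triethylsilyloxy)but-2-ene | CC[Si](CC)(CC)OC/C=C(/CO[Si](C)(C)C(C)(C)C)CCC1OCCO1 | intermediate
7 | (4E)-4-(TBSO-methyl)-6-hydroxyhex-4-enal | OC/C=C(/CO[Si](C)(C)C(C)(C)C)CCC=O | intermediate
8 | (1,3-dioxolan-2-ylmethyl)triphenylphosphonium bromide | [Br-].C1COC(C[P+](c2ccccc2)(c2ccccc2)c2ccccc2)O1 | starting material
9 | [(1,3-dioxolan-2-yl)methylidene]triphenylphosphorane | C1COC(C=P(c2ccccc2)(c2ccccc2)c2ccccc2)O1 | intermediate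
10 | [(1,3-dioxolan-2-yl)(iodo)methyl]triphenylphosphonium iodide (racemic) | [I-].IC(C1OCCO1)[P+](c1ccccc1)(c1ccccc1)c1ccccc1 | intermediate
11 | [(1,3-dioxolan-2-yl)(iodo)methylidene]triphenylphosphorane | IC(C1OCCO1)=P(c1ccccc1)(c1ccccc1)c1ccccc1 | intermediate
12 | (2E,6Z)-3-(TBSO-methyl)-7-(1,3-dioxolan-2-yl)-7-iodohepta-2,6-dien-1-ol | OC/C=C(/CO[Si](C)(C)C(C)(C)C)CC/C=C(/C1OCCO1)I | intermediate
13 | (2E,6Z)-3-(TBSO-methyl)-7-(1,3-dioxolan-2-yl)-7-iodohepta-2,6-dienal | O=C/C=C(/CO[Si](C)(C)C(C)(C)C)CC/C=C(/C1OCCO1)I | intermediate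
14 | vinylmagnesium bromide | C=C[Mg]Br | starting material
15 | rac-(4E,8Z)-5-(TBSO-methyl)-9-(1,3-dioxolan-2-yl)-9-iodonona-1,4,8-trien-3-ol | C=CC(O)/C=C(/CO[Si](C)(C)C(C)(C)C)CC/C=C(/C1OCCO1)I | intermediate
16 | 2-(bromomethyl)prop-2-enoic acid | C=C(CBr)C(=O)O | starting material
17 | (3S,4E,8Z)-5-(TBSO-methyl)-9-(1,3-dioxolan-2-yl)-9-iodonona-1,4,8-trien-3-yl 2-(bromomethyl)prop-2-enoate | C=C(CBr)C(=O)O[C@@H](C=C)/C=C(/CO[Si](C)(C)C(C)(C)C)CC/C=C(/C1OCCO1)I | intermediate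
18 | (5R)-3-(bromomethyl)-5-[(1E,5Z)-2-(TBSO-methyl)-6-(1,3-dioxolan-2-yl)-6-iodohexa-1,5-dien-1-yl]furan-2(5H)-one | BrCC1=C[C@@H](/C=C(/CO[Si](C)(C)C(C)(C)C)CC/C=C(/C2OCCO2)I)OC1=O | intermediate
19 | 2,2-dimethoxyacetaldehyde | COC(OC)C=O | starting material
20 | (4R,5R)-4-[(1R)-1-hydroxy-2,2-dimethoxyethyl]-3-methylidene-5-[(1E,5Z)-2-(TBSO-methyl)-6-(1,3-dioxolan-2-yl)-6-iodohexa-1,5-dien-1-yl]oxolan-2-one | C=C1C(=O)O[C@H](/C=C(/CO[Si](C)(C)C(C)(C)C)CC/C=C(/C2OCCO2)I)[C@H]1[C@@H](O)C(OC)OC | intermediate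
21 | (2R)-2-methylbutanoic acid | CC[C@@H](C)C(=O)O | starting material
22 | (1R)-2,2-dimethoxy-1-[(2R,3S)-4-methylidene-5-oxo-2-[(1E,5Z)-2-(TBSO-methyl)-6-(1,3-dioxolan-2-yl)-6-iodohexa-1,5-dien-1-yl]oxolan-3-yl]ethyl (2R)-2-methylbutanoate | C=C1C(=O)O[C@H](/C=C(/CO[Si](C)(C)C(C)(C)C)CC/C=C(/C2OCCO2)I)[C@H]1[C@@H](OC(=O)[C@H](C)CC)C(OC)OC | intermediate
23 | (1R)-1-[(2R,3S)-2-[(1E,5Z)-6-formyl-2-(hydroxymethyl)-6-iodohexa-1,5-dien-1-yl]-4-methylidene-5-oxooxolan-3-yl]-2-oxoethyl (2R)-2-methylbutanoate | C=C1C(=O)O[C@H](/C=C(/CO)CC/C=C(/C=O)I)[C@H]1[C@@H](OC(=O)[C@H](C)CC)C=O | intermediate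
24 | [(3aS,4R,5S,6E,10E,11aR)-6-formyl-5-hydroxy-10-(hydroxymethyl)-3-methylidene-2-oxo-3a,4,5,8,9,11a-hexahydrocyclodeca[b]furan-4-yl] (2R)-2-methylbutanoate | C=C1C(=O)O[C@@H]2/C=C(/CO)CC/C=C(/C=O)[C@H](O)[C@H](OC(=O)[C@H](C)CC)[C@@H]12 | target

**Step count and risks**

Total step count: 13. Longest linear sequence: 13 steps (from 1; all other inputs are bought reagents).

The three steps most likely to fail:

Step 5 (iodo-Wittig). The acetal-bearing iodo ylide is an untested member of its class; it may lose alkoxide, give the iodine-free alkene, or react poorly with the hydroxy aldehyde. The fallback builds the iodo-enal in three known operations. It sets out from 7: Wittig reaction with (triphenylphosphoranylidene)acetaldehyde in toluene at 40 °C gives (2E,6E)-8-hydroxy-6-(TBSO-methyl)octa-2,6-dienal F1. α-Iodination with I2, DMAP (0.2 equiv) and K2CO3 in THF/H2O gives (2Z,6E)-8-hydroxy-2-iodo-6-(TBSO-methyl)octa-2,6-dienal F2. Acetalisation with 1,2-bis(trimethylsilyloxy)ethane and TMSOTf (5 mol %) in CH2Cl2 at −78 °C, followed by K2CO3 in MeOH to free the hydroxyl, comes back to the route at 12.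

Step 8 (the proposed esterification). Possible failures are an uncatalysed acid-promoted ionisation that gives racemic or conjugated dienyl esters, consumption of the allylic bromide of 16 by the monovalent iridium catalyst, or low enantioselectivity. The fallback is a classical resolution followed by acylation. It sets out from 15: Candida antarctica lipase B with vinyl acetate in methyl tert-butyl ether at 30 °C, run to about 52% conversion, acetylates the 3R enantiomer to (3R,4E,8Z)-5-(TBSO-methyl)-9-(1,3-dioxolan-2-yl)-9-iodonona-1,4,8-trien-3-yl acetate F4 and leaves (3S,4E,8Z)-5-(TBSO-methyl)-9-(1,3-dioxolan-2-yl)-9-iodonona-1,4,8-trien-3-ol F3 (at most 50%). F3 is esterified with 16 and DIC in CH2Cl2 at 0 °C, which comes back to the route at 17.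

Step 13 (ring closure). Risks are oligomerisation, the wrong C9 epimer, interference by the free C14 enal with divalent chromium, and O8→O9 acyl migration at the chromium alkoxide stage. The fallback changes the order of events: the ring is closed while C14 is still an acetal and O15 is silylated, and the C9 aldehyde is made by oxidation instead of acetal hydrolysis. It sets out from 18:

- Barbier reaction (Zn, THF/aq. NH4Cl) with 2-[(4-methoxybenzyl)oxy]acetaldehyde gives (4R,5R)-4-[(1R)-1-hydroxy-2-[(4-methoxybenzyl)oxy]ethyl]-3-methylidene-5-[(1E,5Z)-2-(TBSO-methyl)-6-(1,3-dioxolan-2-yl)-6-iodohexa-1,5-dien-1-yl]oxolan-2-one F5.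
- Esterification with 21 (DIC, DMAP) gives (1R)-2-[(4-methoxybenzyl)oxy]-1-[(2R,3S)-4-methylidene-5-oxo-2-[(1E,5Z)-2-(TBSO-methyl)-6-(1,3-dioxolan-2-yl)-6-iodohexa-1,5-dien-1-yl]oxolan-3-yl]ethyl (2R)-2-methylbutanoate F6.
- DDQ in CH2Cl2/pH 7 buffer gives (1R)-2-hydroxy-1-[(2R,3S)-4-methylidene-5-oxo-2-[(1E,5Z)-2-(TBSO-methyl)-6-(1,3-dioxolan-2-yl)-6-iodohexa-1,5-dien-1-yl]oxolan-3-yl]ethyl (2R)-2-methylbutanoate F7.
- Dess–Martin periodinane with NaHCO3 gives (1R)-1-[(2R,3S)-4-methylidene-5-oxo-2-[(1E,5Z)-2-(TBSO-methyl)-6-(1,3-dioxolan-2-yl)-6-iodohexa-1,5-dien-1-yl]oxolan-3-yl]-2-oxoethyl (2R)-2-methylbutanoate F8.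
- CrCl2 with NiCl2 (cat.) in DMSO/THF at 2 mM gives [(3aS,4R,5S,6E,10E,11aR)-6-(1,3-dioxolan-2-yl)-5-hydroxy-10-(TBSO-methyl)-3-methylidene-2-oxo-3a,4,5,8,9,11a-hexahydrocyclodeca[b]furan-4-yl] (2R)-2-methylbutanoate F9.
- TFA/H2O in CH2Cl2 at 0 °C removes the dioxolane and the silyl ether and comes back to the route at 24.

Further compounds

F1 | step 5 | (2E,6E)-8-hydroxy-6-(TBSO-methyl)octa-2,6-dienal | OC/C=C(/CO[Si](C)(C)C(C)(C)C)CC/C=C/C=O
F2 | step 5 | (2Z,6E)-8-hydroxy-2-iodo-6-(TBSO-methyl)octa-2,6-dienal | OC/C=C(/CO[Si](C)(C)C(C)(C)C)CC/C=C(/C=O)I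
F3 | step 8 | (3S,4E,8Z)-5-(TBSO-methyl)-9-(1,3-dioxolan-2-yl)-9-iodonona-1,4,8-trien-3-ol | C=C[C@H](O)/C=C(/CO[Si](C)(C)C(C)(C)C)CC/C=C(/C1OCCO1)I
F4 | step 8 | (3R,4E,8Z)-5-(TBSO-methyl)-9-(1,3-dioxolan-2-yl)-9-iodonona-1,4,8-trien-3-yl acetate | C=C[C@@H](OC(C)=O)/C=C(/CO[Si](C)(C)C(C)(C)C)CC/C=C(/C1OCCO1)I
F5 | step 13 | (4R,5R)-4-[(1R)-1-hydroxy-2-[(4-methoxybenzyl)oxy]ethyl]-3-methylidene-5-[(1E,5Z)-2-(TBSO-methyl)-6-(1,3-dioxolan-2-yl)-6-iodohexa-1,5-dien-1-yl]oxolan-2-one | C=C1C(=O)O[C@H](/C=C(/CO[Si](C)(C)C(C)(C)C)CC/C=C(/C2OCCO2)I)[C@H]1[C@@H](O)COCc3ccc(OC)cc3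
F6 | step 13 | (1R)-2-[(4-methoxybenzyl)oxy]-1-[(2R,3S)-4-methylidene-5-oxo-2-[(1E,5Z)-2-(TBSO-methyl)-6-(1,3-dioxolan-2-yl)-6-iodohexa-1,5-dien-1-yl]oxolan-3-yl]ethyl (2R)-2-methylbutanoate | C=C1C(=O)O[C@H](/C=C(/CO[Si](C)(C)C(C)(C)C)CC/C=C(/C2OCCO2)I)[C@H]1[C@@H](OC(=O)[C@H](C)CC)COCc3ccc(OC)cc3
F7 | step 13 | (1R)-2-hydroxy-1-[(2R,3S)-4-methylidene-5-oxo-2-[(1E,5Z)-2-(TBSO-methyl)-6-(1,3-dioxolan-2-yl)-6-iodohexa-1,5-dien-1-yl]oxolan-3-yl]ethyl (2R)-2-methylbutanoate | C=C1C(=O)O[C@H](/C=C(/CO[Si](C)(C)C(C)(C)C)CC/C=C(/C2OCCO2)I)[C@H]1[C@@H](OC(=O)[C@H](C)CC)CO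
F8 | step 13 | (1R)-1-[(2R,3S)-4-methylidene-5-oxo-2-[(1E,5Z)-2-(TBSO-methyl)-6-(1,3-dioxolan-2-yl)-6-iodohexa-1,5-dien-1-yl]oxolan-3-yl]-2-oxoethyl (2R)-2-methylbutanoate | C=C1C(=O)O[C@H](/C=C(/CO[Si](C)(C)C(C)(C)C)CC/C=C(/C2OCCO2)I)[C@H]1[C@@H](OC(=O)[C@H](C)CC)C=O
F9 | step 13 | [(3aS,4R,5S,6E,10E,11aR)-6-(1,3-dioxolan-2-yl)-5-hydroxy-10-(TBSO-methyl)-3-methylidene-2-oxo-3a,4,5,8,9,11a-hexahydrocyclodeca[b]furan-4-yl] (2R)-2-methylbutanoate | C=C1C(=O)O[C@@H]2/C=C(/CO[Si](C)(C)C(C)(C)C)CC/C=C(/C3OCCO3)[C@H](O)[C@H](OC(=O)[C@H](C)CC)[C@@H]12
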